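Start at early times and set the delta run beside the beta run: their starting material and free catalyst charges match and their second substrate charges differ, so dividing one run's target by the other's at the same clock reading makes time drop out. At 120 s the target reads 33.9% in beta and 36.5% in delta. Divide the logarithm of that ratio by the logarithm of the charge ratio to get −0.163, and call this the second-substrate slope, an apparent order read across two runs. The scatter of the two readings puts about 0.0445 on it.

| flask | starting material | second substrate | free catalyst | remark |
|---|---|---|---|---|
| delta | 20 mM | 28 mM | 0.20 mM | run made earlier |
| beta | 20 mM | 44 mM | 0.20 mM | run made earlier |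
| eta | 40 mM | 20 mM | 0.20 mM | run made earlier |
| flask | 20 mM | 20.0 mM | 0.20 mM |  |

- delta (time / s: target / %, starting material / %): 10.0: 4.2, 95.9; 30.0: 9.8, 89.8; 60.0: 18.8, 79.8; 80.0: 25.3, 74.2; 120: 36.5, 63.5
- beta (time / s: target / %, starting material / %): 10.0: 2.9, 96.9; 30.0: 8.6, 91.2; 60.0: 16.9, 82.3; 80.0: 22.9, 76.8; 120: 33.9, 67.1
- eta (time / s: target / %, starting material / %): 25.0: 5.6, 93.3; 50.0: 12.0, 88.1; 80.0: 19.4, 80.4; 90.0: 21.9, 78.4; 120: 29.1, 71.6

(each reading ± 0.5 percentage points)

- apparent order in free catalyst when 30% of the starting material are converted (percent change of the rate of making target for one percent more free catalyst charged)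
- apparent order in second substrate when 30% of the starting material are converted (percent change of the rate of making target for one percent more second substrate charged)

- no earlier run changes the charge of free catalyst; that part of a forecast is a guess

Now apply the bench rule that, with the starting material and free catalyst charges held, rate goes as second substrate charge to a fixed power. It makes the new flask's target per unit time 1.06 times that of delta, and it makes the slope itself my answer for the order in second substrate. The rule's border is close, though: the new flask's second substrate charge is 0.714 of delta's, lower than in either run of the pair, so this is extrapolation. The eta run does stand at that charge, but with 2.00 times the starting material, so setting it beside delta changes two charges at once.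

The forecast gives −0.1 (−0.45 to 0.35) for the second substrate, less negative than my slope, saying “the order may drift toward zero or positive”. For the free catalyst it gives 1 (0.6 to 1.5).

The new flask gives 0.87 in free catalyst and −0.15 in second substrate, beside the slope −0.163, and its 25.1% target at 1.25 min is 1.06 times delta's target per unit time up to 80.0 s, beside the scaled 1.06. starting material + free catalyst ⇌ catalyst intermediate A (K = 1200 L mol⁻¹, k = 89.1 L mol⁻¹ s⁻¹); 2 free catalyst ⇌ resting dimer, settled at all times (K = 5600 L mol⁻¹); catalyst intermediate A → free catalyst + target (k = 0.730 s⁻¹); catalyst intermediate B → free catalyst + second product (k = 0.837 s⁻¹); second substrate + free catalyst ⇌ catalyst intermediate B (K = 38.6 L mol⁻¹, k = 538 L mol⁻¹ s⁻¹)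

In the new flask, catalyst intermediate A has a half-life of 0.95 s by its step to target at 1.13 min, far shorter than the 1.49 min taken to reach 30% conversion. In the new flask, catalyst intermediate B is made 1.00 times as fast as it is used up at 1.13 min, each step taken net, a quasi-steady state, and at 30% conversion 16.8% of the catalyst is catalyst intermediate B and 15.6% is resting dimer.

The runs were generated by integration with constants of no real substance; scatter was added.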